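An easy step first: each J that reaches X takes 3 L and gives 3 G, so the charge of L sets how much X can form.

| setting | epsilon | beta | theta | delta |
|---|---|---|---|---|
| J | 20 mM | 20 mM | 20 mM | 20 mM (fed, over 9.60 min) |
| L | 22.0 mM (fed, over 9.60 min) | 22.0 mM | 22.0 mM | 22.0 mM |
| G | 100 mM | 100 mM | 100 mM | 100 mM |
| time | 12 min | 12 min |  | 12 min |
| remark | a stirred flask in which L is dosed at a steady rate over 9.60 min without added volume, worked up at 12 min | a closed flask charged with all of it at once and left for 12 min | a single well-mixed tank run continuously and read at steady state, 12 min in it on average | a stirred flask in which J is dosed at a steady rate over 9.60 min without added volume, worked up at 12 min |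

* the set-up with the highest amount of D at the outlet or at the end, in percent of the J put in ("none" if the first two lie within 2 percentage points) (epsilon / beta / theta / delta / none)
* amount of D at the outlet or at the end, in percent of the J put in, epsilon
* amount of D at the outlet or at the end, in percent of the J put in, beta
* amount of D at the outlet or at the end, in percent of the J put in, theta
* amount of D at the outlet or at the end, in percent of the J put in, delta

- the stated concentrations are those of everything mixed, before any reaction; amounts are the same in each set-up
- the feed brings no volume worth counting
- run time (epsilon): 12 min

    J + L ⇌ G + D (K1 = 2.4, k1 = 100 L mol⁻¹ min⁻¹)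
    D + L ⇌ G + Z (K2 = 12, k2 = 98 L mol⁻¹ min⁻¹)
    Z + L ⇌ G + X (K3 = 310, k3 = 270 L mol⁻¹ min⁻¹)
    D ⇌ E (K4 = 3.9, k4 = 0.066 min⁻¹)

We reckon D as a small correction to the large split between J and X.

1. By forward rates at the charged amounts, the slowest of the quick steps has a half-life of 0.321 min, far shorter than 12 min. We therefore treat steps 1 to 3 as a pre-equilibrium. Each ratio of neighbours then equals its constant times free L over G, so D over J is 2.4 times that ratio.

2. We leave out the leak to E to keep the sum short, at a cost: its half-life of 11 min is about the run time of 12 min, so our figure for D will stand on the high side.

3. First way: put the L into X. That gives 7.33 mM of X and leaves 12.7 mM of J. The three steps together have the constant 8930, so X over J gives a ratio of 0.0402, and D comes to 6.11% of the J charged.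

4. This way cheats. It spends the L on X, yet its own ratio needs 4.71 mM of L free.

5. Second way: count that free L, together with the L held in D and Z, as taken away from X. With 1.22 mM of D and 0.589 mM of Z, X falls to 4.96 mM and J becomes 13.2 mM.

6. This gives the balance ratio, free L over G once the quick steps stand at balance: 0.0348. D in beta is then 5.52%, lower than the first way by 0.59 percentage points. We take this second figure, with the leak to E still left out.

7. We take the same figure for delta, 5.52%, and as a floor for epsilon, 5.52%, and theta, 5.52%. Our judgement, beyond the reckoning, is that best is none.

The forecast gives 7% for epsilon, 5.5% for beta, 7.4% for theta, 5% for delta and none as best, because D “sits as a small intermediate”.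

The flasks give 6.17% for epsilon, 5.21% for beta, 7.30% for theta and 5.54% for delta. Theta leads epsilon by 1.1 points, less than the margin of 2 points, so best is none.

Beta at 12.0 min holds L at 18.7% of its charge and G at 118% of its own, a read ratio of 0.0349, about the reckoned one. The neighbouring flask is beta with 88 mM of L. There we send the J to X, which leaves 28.0 mM of L free beside 160 mM of G, a ratio of 0.175. D over X is then one over 12 times 310 times that ratio squared, 0.878%. That neighbouring flask gives X at 94.6% and D at 0.692% of the J charged.

The numbers of this flask are assumed, and the outcome is calculated.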